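**Retrosynthetic overview**

1. C10=C11 (E) is cut by a Julia–Kocienski olefination between a C1–C10 dioxolane aldehyde and a C11–C15 styryl phenyltetrazolyl sulfone; the acid is freed last from its ethyl ester.
2. The only ring, the 1,2-dioxolane, is made once and early, as in the presumed biosynthesis: first C5–O by cobalt-mediated capture of O2 at a 5-methylidene skipped dienoate, then C3–O by 5-exo addition of the C5 peroxide to the Δ2 enoate, here under chiral ion-pair control.
3. The skipped dienoate comes from a C4–C5 coupling of an internal alkenylalane with ethyl (E)-4-bromo-3-methylbut-2-enoate.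
4. The alkyne behind the alkenylalane is the one-carbon homologue of (R)-citronellal, which supplies C5–C10, the C7 stereocentre and, as its prenyl alkene, the masked C10 aldehyde.
5. The sulfone comes from 1-phenyl-1H-tetrazole-5-thiol, 5-bromopent-1-ene and styrene (S-alkylation, oxidation, cross-metathesis).

Step 4 is written for whichever ammonium salt, cinchonidine- or cinchonine-derived, delivers 3S. Compound numbers follow the forward route; atom numbers C1–C15 are those of the target chain.

**Route**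

Step 1
Reactants: 1 (R)-citronellal, (3R)-3,7-dimethyloct-6-enal
Product: 2 (4R)-4,8-dimethylnon-7-en-1-yne
Conditions: Ohira–Bestmann reagent (1.3 equiv), K2CO3 (2 equiv), MeOH, 0 → 23 °C
Reagents that add atoms: Ohira–Bestmann reagent, dimethyl (1-diazo-2-oxopropyl)phosphonate, COP(=O)(OC)C(=[N+]=[N-])C(C)=O
Why: Seyferth–Gilbert homologation in its Ohira–Bestmann form turns the aldehyde into a terminal alkyne under mild carbonate conditions; the stereocentre (future C7, R, bought with 1) is β to the carbonyl and is not touched.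

Step 2
Reactants: 2 (4R)-4,8-dimethylnon-7-en-1-yne; 3 ethyl (2E)-4-bromo-3-methylbut-2-enoate
Product: 5 ethyl (2E,7R)-3,7,11-trimethyl-5-methylidenedodeca-2,10-dienoate, via alkenylalane 4 (not isolated)
Conditions: 2 (1.15 equiv), iBu2AlH (1.0 equiv), NiCl2(dppp) (3 mol %), THF, 0 → 23 °C; then 3 (0.9 equiv), Pd(PPh3)4 (5 mol %), 0 → 23 °C
Reagents that add atoms: none
Why: Nickel-catalysed hydroalumination with the dppp ligand is α-selective and puts aluminium on the internal alkyne carbon, and the palladium-catalysed alkenyl–allyl coupling (Negishi type) bonds that carbon to the CH2Br terminus of the allyl unit so that the enoate stays conjugated; no stereocentre is formed.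

Step 3
Reactants: 5 ethyl (2E,7R)-3,7,11-trimethyl-5-methylidenedodeca-2,10-dienoate
Product: 6 ethyl (2E,5R,7R)-3,5,7,11-tetramethyl-5-[(triethylsilyl)peroxy]dodeca-2,10-dienoate (obtained with an equal amount of its 5S epimer, not separated)
Conditions: Co(thd)2 (5 mol %; thd = 2,2,6,6-tetramethylheptane-3,5-dionate), O2 (1 atm), Et3SiH (2 equiv), ClCH2CH2Cl, 23 °C, stopped at about 90 % conversion
Reagents that add atoms: dioxygen, O=O; triethylsilane, CC[SiH](CC)CC
Why: Isayama–Mukaiyama hydroperoxysilylation: hydrogen-atom transfer from a cobalt hydride goes to the unhindered 1,1-disubstituted alkene faster than to the trisubstituted prenyl or enoate alkenes, the tertiary C5 radical captures O2 and the peroxide is silylated; C5 is created here without facial bias, so the needed 5R epimer and its 5S epimer form about 1:1 and go on together.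

Step 4
Reactants: 6 ethyl (2E,5R,7R)-3,5,7,11-tetramethyl-5-[(triethylsilyl)peroxy]dodeca-2,10-dienoate (with its 5S epimer)
Product: 8 ethyl 2-[(3S,5R)-5-[(2R)-2,6-dimethylhept-5-en-1-yl]-3,5-dimethyl-1,2-dioxolan-3-yl]acetate, via hydroperoxide 7 (not isolated)
Conditions: O-allyl-N-(9-anthracenylmethyl)cinchonidinium or -cinchoninium bromide (10 mol %, pseudoenantiomer chosen for the 3S configuration), KHF2 (1.5 equiv, ground), toluene, −40 → −20 °C; silica chromatography
Reagents that add atoms: none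
Why: Proposed new method: fluoride carried by the chiral ammonium cation removes the silyl group, the tertiary peroxide anion stays ion-paired with that cation in toluene and adds 5-exo-trig to one face of the enoate (the biosynthetic peroxide-to-enoate closure), and HF protonates the ester enolate; the chosen cation is expected to select the face that gives 3S, so the 5R epimer closes as the matched case to the trans (3S,5R) ring with its two larger arms anti, while the 5S epimer can only give the more crowded cis (3S,5S) ring, which differs in polarity and is removed on silica (at most 50 % of 6 reaches 8); the closest known reactions are cinchona ammonium-controlled conjugate additions of peroxide anions to enones (asymmetric Weitz–Scheffer epoxidation), chiral ammonium fluoride-triggered desilylative Michael additions and base-mediated hydroperoxide oxa-Michael closures to 1,2-dioxolanes.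

Step 5
Reactants: 8 ethyl 2-[(3S,5R)-5-[(2R)-2,6-dimethylhept-5-en-1-yl]-3,5-dimethyl-1,2-dioxolan-3-yl]acetate
Product: 10 ethyl 2-[(3S,5R)-3,5-dimethyl-5-[(2R)-2-methyl-5-oxopentyl]-1,2-dioxolan-3-yl]acetate, via ozonide 9 (not isolated)
Conditions: O3, CH2Cl2, −78 °C (Sudan Red 7B end point); then Me2S (5 equiv), −78 → 23 °C
Reagents that add atoms: ozone, [O-][O+]=O
Why: Ozonolysis (Criegee mechanism, reductive work-up) cleaves the only remaining C=C to the C10 aldehyde; the fully substituted dialkyl peroxide and the ester are inert to ozone and Me2S, and no stereocentre is affected.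

Step 6
Reactants: 11 1-phenyl-1H-tetrazole-5-thiol; 12 5-bromopent-1-ene
Product: 13 5-(pent-4-en-1-ylsulfanyl)-1-phenyl-1H-tetrazole
Conditions: K2CO3 (1.5 equiv), acetone, 23 °C
Reagents that add atoms: none
Why: SN2 S-alkylation of the thiolate of 11 by a primary bromide.

Step 7
Reactants: 13 5-(pent-4-en-1-ylsulfanyl)-1-phenyl-1H-tetrazole
Product: 14 5-(pent-4-ene-1-sulfonyl)-1-phenyl-1H-tetrazole
Conditions: (NH4)6Mo7O24·4H2O (5 mol %), 30 % H2O2 (5 equiv), EtOH, 0 → 23 °C
Reagents that add atoms: hydrogen peroxide, OO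
Why: Molybdate-catalysed peroxide oxidation takes the sulfide to the sulfone and leaves the unactivated terminal alkene alone (chemoselective S-oxidation).

Step 8
Reactants: 14 5-(pent-4-ene-1-sulfonyl)-1-phenyl-1H-tetrazole; 15 styrene
Product: 16 1-phenyl-5-{[(4E)-5-phenylpent-4-en-1-yl]sulfonyl}-1H-tetrazole
Conditions: 15 (3 equiv), second-generation Grubbs catalyst RuCl2(=CHPh)(PCy3)(H2IMes) (3 mol %), CH2Cl2, 40 °C
Reagents that add atoms: none
Why: Olefin cross-metathesis of a terminal alkene with excess styrene gives the conjugated E-alkene under thermodynamic control (E:Z above 20:1).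

Step 9
Reactants: 16 1-phenyl-5-{[(4E)-5-phenylpent-4-en-1-yl]sulfonyl}-1H-tetrazole; 10 ethyl 2-[(3S,5R)-3,5-dimethyl-5-[(2R)-2-methyl-5-oxopentyl]-1,2-dioxolan-3-yl]acetate
Product: 18 ethyl 2-[(3S,5R)-3,5-dimethyl-5-[(2R,5E,9E)-2-methyl-10-phenyldeca-5,9-dien-1-yl]-1,2-dioxolan-3-yl]acetate, via sulfonyl carbanion 17 (not isolated)
Conditions: 16 (1.2 equiv), KN(SiMe3)2 (1.15 equiv), DME, −78 °C, 20 min; then 10 (1.0 equiv), −78 → 23 °C; aqueous work-up
Reagents that add atoms: none
Why: Julia–Kocienski olefination: the premetalated phenyltetrazolyl sulfone adds to the unbranched aldehyde at −78 °C and Smiles rearrangement with loss of SO2 gives the E-alkene (about 10–15:1, minor Z isomer removed on AgNO3-impregnated silica); the base is used up before 10 is added and the dioxolane carries no hydrogen on its peroxide carbons, so neither ester enolisation nor Kornblum–DeLaMare cleavage is expected.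

Step 10
Reactants: 18 ethyl 2-[(3S,5R)-3,5-dimethyl-5-[(2R,5E,9E)-2-methyl-10-phenyldeca-5,9-dien-1-yl]-1,2-dioxolan-3-yl]acetate
Product: 20 2-[(3S,5R)-3,5-dimethyl-5-[(2R,5E,9E)-2-methyl-10-phenyldeca-5,9-dien-1-yl]-1,2-dioxolan-3-yl]acetic acid, via lithium carboxylate 19 (not isolated)
Conditions: LiOH·H2O (3 equiv), THF/H2O 3:1, 0 → 23 °C; then 1 M HCl to pH 3, 0 °C
Reagents that add atoms: lithium hydroxide, [Li+].[OH-]
Why: Saponification of the ethyl ester at or below room temperature and mild acidification give the acid without touching the di-tertiary peroxide, the alkenes or the three stereocentres.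

**Compound list**

1 | (R)-citronellal, (3R)-3,7-dimethyloct-6-enal | C[C@H](CCC=C(C)C)CC=O | starting material
2 | (4R)-4,8-dimethylnon-7-en-1-yne | C[C@H](CCC=C(C)C)CC#C | intermediate
3 | ethyl (2E)-4-bromo-3-methylbut-2-enoate | CCOC(=O)/C=C(\C)CBr | starting material
4 | [(4R)-4,8-dimethylnona-1,7-dien-2-yl]bis(2-methylpropyl)alumane | C[C@H](CCC=C(C)C)CC(=C)[Al](CC(C)C)CC(C)C | intermediate (not isolated)
5 | ethyl (2E,7R)-3,7,11-trimethyl-5-methylidenedodeca-2,10-dienoate | CCOC(=O)/C=C(\C)CC(=C)C[C@H](C)CCC=C(C)C | intermediate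
6 | ethyl (2E,5R,7R)-3,5,7,11-tetramethyl-5-[(triethylsilyl)peroxy]dodeca-2,10-dienoate (5R epimer shown; formed 1:1 with the 5S epimer) | CCOC(=O)/C=C(\C)C[C@](C)(OO[Si](CC)(CC)CC)C[C@H](C)CCC=C(C)C | intermediate
7 | ethyl (2E,5R,7R)-5-hydroperoxy-3,5,7,11-tetramethyldodeca-2,10-dienoate (5R epimer shown) | CCOC(=O)/C=C(\C)C[C@](C)(OO)C[C@H](C)CCC=C(C)C | intermediate (not isolated)
8 | ethyl 2-[(3S,5R)-5-[(2R)-2,6-dimethylhept-5-en-1-yl]-3,5-dimethyl-1,2-dioxolan-3-yl]acetate | C[C@H](CCC=C(C)C)C[C@]1(C)C[C@@](C)(CC(=O)OCC)OO1 | intermediate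
9 | ethyl 2-[(3S,5R)-5-[(2R)-4-(5,5-dimethyl-1,2,4-trioxolan-3-yl)-2-methylbutyl]-3,5-dimethyl-1,2-dioxolan-3-yl]acetate (both configurations at the trioxolane CH) | C[C@H](CCC1OOC(C)(C)O1)C[C@]1(C)C[C@@](C)(CC(=O)OCC)OO1 | intermediate (not isolated)
10 | ethyl 2-[(3S,5R)-3,5-dimethyl-5-[(2R)-2-methyl-5-oxopentyl]-1,2-dioxolan-3-yl]acetate | C[C@H](CCC=O)C[C@]1(C)C[C@@](C)(CC(=O)OCC)OO1 | intermediate
11 | 1-phenyl-1H-tetrazole-5-thiol | Sc1nnnn1-c1ccccc1 | starting material
12 | 5-bromopent-1-ene | C=CCCCBr | starting material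
13 | 5-(pent-4-en-1-ylsulfanyl)-1-phenyl-1H-tetrazole | C=CCCCSc1nnnn1-c1ccccc1 | intermediate
14 | 5-(pent-4-ene-1-sulfonyl)-1-phenyl-1H-tetrazole | C=CCCCS(=O)(=O)c1nnnn1-c1ccccc1 | intermediate
15 | styrene | C=Cc1ccccc1 | starting material
16 | 1-phenyl-5-{[(4E)-5-phenylpent-4-en-1-yl]sulfonyl}-1H-tetrazole | O=S(=O)(CCC/C=C/c1ccccc1)c1nnnn1-c1ccccc1 | intermediate
17 | potassium (4E)-5-phenyl-1-[(1-phenyl-1H-tetrazol-5-yl)sulfonyl]pent-4-en-1-ide | [K+].O=S(=O)([CH-]CC/C=C/c1ccccc1)c1nnnn1-c1ccccc1 | intermediate (not isolated)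
18 | ethyl 2-[(3S,5R)-3,5-dimethyl-5-[(2R,5E,9E)-2-methyl-10-phenyldeca-5,9-dien-1-yl]-1,2-dioxolan-3-yl]acetate | C[C@H](CC/C=C/CC/C=C/c1ccccc1)C[C@]1(C)C[C@@](C)(CC(=O)OCC)OO1 | intermediate
19 | lithium 2-[(3S,5R)-3,5-dimethyl-5-[(2R,5E,9E)-2-methyl-10-phenyldeca-5,9-dien-1-yl]-1,2-dioxolan-3-yl]acetate | [Li+].C[C@H](CC/C=C/CC/C=C/c1ccccc1)C[C@]1(C)C[C@@](C)(CC(=O)[O-])OO1 | intermediate (not isolated)
20 | 2-[(3S,5R)-3,5-dimethyl-5-[(2R,5E,9E)-2-methyl-10-phenyldeca-5,9-dien-1-yl]-1,2-dioxolan-3-yl]acetic acid | C[C@H](CC/C=C/CC/C=C/c1ccccc1)C[C@]1(C)C[C@@](C)(CC(=O)O)OO1 | target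

**Step count and risks**

Total step count: 10. Longest linear sequence: 7 (steps 1, 2, 3, 4, 5, 9, 10); the sulfone branch (steps 6–8) joins at step 9.

Stereochemistry summary: C7 is bought with 1; C5 is formed unselectively in step 3 and sorted in step 4; C3 is set in step 4. Nothing after step 4 touches a stereocentre.

The three steps most likely to fail:

**Step 4 (new ring closure; face control by the ion pair may be weak, and the ester enolate may close onto the O–O bond to an epoxide).** The fallback sets out from 2 and comes back at 8. Alkyne 2 is carboaluminated (Me3Al, Cp2ZrCl2 cat., CH2Cl2) and the alkenylalane is acylated with acetyl chloride to give (3E,6R)-4,6,10-trimethylundeca-3,9-dien-2-one F1. 50 % H2O2 with LiOH (5 mol %) in MeOH at 0 °C adds to the enone, and the adduct closes to the peroxyhemiketal 5-[(2R)-2,6-dimethylhept-5-en-1-yl]-3,5-dimethyl-1,2-dioxolan-3-ol F2. MeOH with TsOH gives the methyl peroxyketal 5-[(2R)-2,6-dimethylhept-5-en-1-yl]-3-methoxy-3,5-dimethyl-1,2-dioxolane F3. TiCl4 with 1-ethoxy-1-(trimethylsilyloxy)ethene in CH2Cl2 at −78 °C ionises F3 to the peroxycarbenium ion and installs the CH2CO2Et arm at C3, which returns to 8. Here 8 is formed beside its ring stereoisomers, ethyl 2-[5-[(2R)-2,6-dimethylhept-5-en-1-yl]-3,5-dimethyl-1,2-dioxolan-3-yl]acetate as the (3R,5S), (3S,5S) and (3R,5R) isomers F4, which are removed by preparative HPLC. This fallback gives no stereocontrol in the ring and relies on that separation.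

**Step 3 (the prenyl alkene may compete for the cobalt hydride).** The fallback sets out from 5 and comes back at 10. mCPBA (1.0 equiv, CH2Cl2, −20 °C) first converts the more electron-rich trisubstituted alkene of 5 into ethyl (2E,7R)-9-(3,3-dimethyloxiran-2-yl)-3,7-dimethyl-5-methylidenenon-2-enoate F5. Peroxysilylation as in step 3 then has a single reactive alkene and gives ethyl (2E,5R,7R)-9-(3,3-dimethyloxiran-2-yl)-3,5,7-trimethyl-5-[(triethylsilyl)peroxy]non-2-enoate F6 (with its 5S epimer). Closure as in step 4 gives ethyl 2-[(3S,5R)-5-[(2R)-4-(3,3-dimethyloxiran-2-yl)-2-methylbutyl]-3,5-dimethyl-1,2-dioxolan-3-yl]acetate F7. H5IO6 in THF/Et2O at 0 °C cleaves the epoxide to the aldehyde and returns to 10, so step 5 is not needed.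

**Step 2 (α-selectivity of the hydroalumination and survival of the ester next to the alane).** The fallback sets out from 2 and comes back at 5. Bromoboration of 2 with B-bromo-9-borabicyclo[3.3.1]nonane (CH2Cl2, 0 °C) and protodeboronation with AcOH give the isolable internal alkenyl bromide (4R)-2-bromo-4,8-dimethylnona-1,7-diene F8. t-BuLi (2 equiv, −78 °C) and then ZnBr2 give bromo[(4R)-4,8-dimethylnona-1,7-dien-2-yl]zinc F9, which couples with 3 under Pd(PPh3)4 in THF and returns to 5.

**Further compounds**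

F1 | step 4 | (3E,6R)-4,6,10-trimethylundeca-3,9-dien-2-one | CC(=O)/C=C(\C)C[C@H](C)CCC=C(C)C
F2 | step 4 | 5-[(2R)-2,6-dimethylhept-5-en-1-yl]-3,5-dimethyl-1,2-dioxolan-3-ol (C3 and C5 epimers) | C[C@H](CCC=C(C)C)CC1(C)CC(C)(O)OO1
F3 | step 4 | 5-[(2R)-2,6-dimethylhept-5-en-1-yl]-3-methoxy-3,5-dimethyl-1,2-dioxolane (C3 and C5 epimers) | C[C@H](CCC=C(C)C)CC1(C)CC(C)(OC)OO1
F4 | step 4 | ethyl 2-[5-[(2R)-2,6-dimethylhept-5-en-1-yl]-3,5-dimethyl-1,2-dioxolan-3-yl]acetate, (3R,5S), (3S,5S) and (3R,5R) isomers | C[C@H](CCC=C(C)C)CC1(C)CC(C)(CC(=O)OCC)OO1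
F5 | step 3 | ethyl (2E,7R)-9-(3,3-dimethyloxiran-2-yl)-3,7-dimethyl-5-methylidenenon-2-enoate (both epoxide configurations) | CCOC(=O)/C=C(\C)CC(=C)C[C@H](C)CCC1OC1(C)C
F6 | step 3 | ethyl (2E,5R,7R)-9-(3,3-dimethyloxiran-2-yl)-3,5,7-trimethyl-5-[(triethylsilyl)peroxy]non-2-enoate (5R epimer shown) | CCOC(=O)/C=C(\C)C[C@](C)(OO[Si](CC)(CC)CC)C[C@H](C)CCC1OC1(C)C
F7 | step 3 | ethyl 2-[(3S,5R)-5-[(2R)-4-(3,3-dimethyloxiran-2-yl)-2-methylbutyl]-3,5-dimethyl-1,2-dioxolan-3-yl]acetate | C[C@H](CCC1OC1(C)C)C[C@]1(C)C[C@@](C)(CC(=O)OCC)OO1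
F8 | step 2 | (4R)-2-bromo-4,8-dimethylnona-1,7-diene | C[C@H](CCC=C(C)C)CC(Br)=C
F9 | step 2 | bromo[(4R)-4,8-dimethylnona-1,7-dien-2-yl]zinc | C[C@H](CCC=C(C)C)CC(=C)[Zn]Br
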